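**Retrosynthetic overview**

- The target, 3-(4-hydroxyphenyl)-5-methoxy-4,7-diphenyl-1-benzofuran-2,6-dione, is a ring A para-quinone methide. It is traced back by removal of two hydrogens (C3–H and O6–H) to the 6-hydroxy lactone 22, and from there to the O6-benzyl, O4'-pivaloyl lactone 19.
- Key disconnection: the C4–phenyl and C7–phenyl bonds are cut together, giving dibromide 15 and two phenylboronic acids. The strategy rests on the fact that these two phenyls sit para to each other on the hexasubstituted carbocycle (ring A), C4 between C3a and C5(OMe) and C7 between C6(O) and C7a(O1), and that these are the only two CH positions of a 5,6-dioxygenated 3-arylbenzofuran-2(3H)-one.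
- Dibromide 15 comes from nuclear dibromination of pivalate 11, which comes from lactone phenol 9. Lactone 9 is made by acid condensation of 3-(benzyloxy)-4-methoxyphenol 6 with 4-hydroxymandelic acid, which forms the C3–C3a bond and the lactone. Phenol 6 comes from isovanillin by benzylation and Baeyer–Villiger oxidation.
- Ring order: ring A is bought with isovanillin, ring B (the lactone) closes in step 3, and no ring is formed afterwards.

Key step: step 6

Remark: benzofuranone numbering is used (O1, C2 lactone carbonyl, C3, C3a, C4–C7, C7a; ring A is the carbocycle, ring B the lactone). C3 is a stereocentre in 9–22, carried as the racemate and removed in step 9. The oxidised lactone is assumed to rest as the ring A quinone methide tautomer drawn for the target.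

**Route**

Step 1
Reactants: 1 isovanillin; 2 benzyl bromide
Product: 3 3-(benzyloxy)-4-methoxybenzaldehyde
Conditions: K2CO3, DMF, 60 °C
Reagents that add atoms: benzyl bromide, BrCc1ccccc1
Why: Williamson ether synthesis, in which the phenoxide of isovanillin displaces bromide from benzyl bromide and the aldehyde is inert to K2CO3 in DMF.

Step 2
Reactants: 3 3-(benzyloxy)-4-methoxybenzaldehyde; 4 meta-chloroperbenzoic acid (mCPBA)
Product: 6 3-(benzyloxy)-4-methoxyphenol, via aryl formate 5 (not isolated)
Conditions: mCPBA, CH2Cl2, 0 °C to rt; aq. NaHCO3 wash; then K2CO3 (cat.), MeOH, rt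
Reagents that add atoms: mCPBA, OOC(=O)c1cccc(Cl)c1
Why: Baeyer–Villiger (Dakin-type) oxidation, in which the electron-rich aryl group migrates in the Criegee adduct to give formate 5, and mild transesterification with methanol then frees the phenol without touching the benzyl ether.

Step 3
Reactants: 6 3-(benzyloxy)-4-methoxyphenol; 7 4-hydroxymandelic acid (racemic)
Product: 9 6-(benzyloxy)-3-(4-hydroxyphenyl)-5-methoxy-1-benzofuran-2(3H)-one (racemic), via hydroxy acid 8 (not isolated)
Conditions: TsOH·H2O (20 mol%), toluene/1,4-dioxane, 90 °C, Dean–Stark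
Reagents that add atoms: 4-hydroxymandelic acid, OC(C(=O)O)c1ccc(O)cc1
Why: Acid-catalysed Friedel–Crafts hydroxyalkylation followed by lactonisation (the mandelic acid–phenol route to 3-arylbenzofuran-2(3H)-ones), in which the para-hydroxybenzyl cation from 7 attacks 6 at the carbon ortho to the hydroxyl and para to the benzyloxy group, the most activated and least hindered site, and hydroxy acid 8 closes ring B with loss of water, giving C3 as the racemate.

Step 4
Reactants: 9 6-(benzyloxy)-3-(4-hydroxyphenyl)-5-methoxy-1-benzofuran-2(3H)-one; 10 pivaloyl chloride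
Product: 11 4-[6-(benzyloxy)-5-methoxy-2-oxo-2,3-dihydro-1-benzofuran-3-yl]phenyl pivalate (racemic)
Conditions: PivCl (1.1 equiv), pyridine, CH2Cl2, 0 °C to rt, no DMAP
Reagents that add atoms: pivaloyl chloride, CC(C)(C)C(=O)Cl
Why: Acylation of a phenol by an acid chloride through the N-acylpyridinium ion, where pyridine is too weak a base to form the lactone enolate (no DMAP or trialkylamine is present), so only the phenolic oxygen should be pivaloylated.

Step 5
Reactants: 11 4-[6-(benzyloxy)-5-methoxy-2-oxo-2,3-dihydro-1-benzofuran-3-yl]phenyl pivalate; 12 N-bromosuccinimide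
Product: 15 4-[6-(benzyloxy)-4,7-dibromo-5-methoxy-2-oxo-2,3-dihydro-1-benzofuran-3-yl]phenyl pivalate (racemic), via 7-bromo lactone 13 (not isolated), via 4-bromo lactone 14 (not isolated)
Conditions: NBS (2.2 equiv), TFA (10 mol%), MeCN, 0 °C to rt, dark
Reagents that add atoms: N-bromosuccinimide, O=C1CCC(=O)N1Br
Why: Electrophilic aromatic bromination with NBS in acetonitrile, in which ring A, with two alkoxy donors and the lactone oxygen, should react at its only free positions C7 (ortho to the benzyloxy group and to O1) and C4 (ortho to the methoxy group, para to O1) far faster than the pivalate-deactivated aryl ring, while the absence of light and base favours ionic ring bromination over substitution at C3–H.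

Step 6
Reactants: 15 4-[6-(benzyloxy)-4,7-dibromo-5-methoxy-2-oxo-2,3-dihydro-1-benzofuran-3-yl]phenyl pivalate; 16 phenylboronic acid
Product: 19 4-[6-(benzyloxy)-5-methoxy-2-oxo-4,7-diphenyl-2,3-dihydro-1-benzofuran-3-yl]phenyl pivalate (racemic), via 4-bromo-7-phenyl lactone 17 (not isolated), via 7-bromo-4-phenyl lactone 18 (not isolated)
Conditions: PhB(OH)2 (3.5 equiv), Pd(OAc)2 (5 mol%), SPhos (10 mol%), K3PO4 (anhydrous, 5 equiv), toluene, 100 °C, argon; 1 M HCl work-up
Reagents that add atoms: phenylboronic acid, OB(O)c1ccccc1
Why: Zerovalent palladium carrying one SPhos ligand, formed in the flask from Pd(OAc)2, inserts into each C–Br bond in turn, the phenylboronate made from phenylboronic acid and K3PO4 transfers phenyl to the divalent arylpalladium bromide, and reductive elimination forms the C4–phenyl and C7–phenyl bonds, so that monobromides 17 and 18 converge on 19 whichever bromide reacts first. The closest known reaction type is the Suzuki–Miyaura coupling of di-ortho-substituted, electron-rich aryl bromides with bulky dialkylbiarylphosphines, which is established for tri- and tetra-ortho-substituted biaryls. No ring is closed and no stereocentre is created; the existing C3 centre is racemic and rests as its potassium enolate under the base, which the HCl work-up reprotonates to the closed lactone. The step needs complete twofold coupling without protodebromination and without arylation at C3 of the enolate: excess boronic acid and fast transmetalation at the monoligated palladium centre address the first, and the tertiary, doubly flanked enolate carbon facing a di-ortho-substituted arylpalladium addresses the second. Site selectivity is not required because C4 and C7 receive the same group, and the aryl pivalate C–O bond is inert to palladium under these conditions.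

Step 7
Reactants: 19 4-[6-(benzyloxy)-5-methoxy-2-oxo-4,7-diphenyl-2,3-dihydro-1-benzofuran-3-yl]phenyl pivalate
Product: 21 6-(benzyloxy)-3-(4-hydroxyphenyl)-5-methoxy-4,7-diphenyl-1-benzofuran-2(3H)-one (racemic), via ring-opened hydroxy acid 20 (not isolated)
Conditions: LiOH·H2O (6 equiv), THF/MeOH/H2O, rt to 40 °C, argon; then 2 M HCl; then TsOH·H2O (cat.), toluene, 80 °C
Reagents that add atoms: none
Why: Saponification, in which hydroxide cleaves the aryl pivalate and opens the lactone to the salt of 20, and acidification with warming under TsOH catalysis recloses the five-membered aryl lactone while the benzyl and methyl ethers are inert to both media.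

Step 8
Reactants: 21 6-(benzyloxy)-3-(4-hydroxyphenyl)-5-methoxy-4,7-diphenyl-1-benzofuran-2(3H)-one
Product: 22 6-hydroxy-3-(4-hydroxyphenyl)-5-methoxy-4,7-diphenyl-1-benzofuran-2(3H)-one (racemic)
Conditions: H2 (1 atm), Pd/C (10 wt% Pd), EtOAc/MeOH, rt; filtered under argon and used directly
Reagents that add atoms: none
Why: Catalytic hydrogenolysis of a benzyl aryl ether over Pd/C, under which the lactone, the methyl ether and the aryl rings should not be reduced at 1 atm and room temperature.

Step 9
Reactants: 22 6-hydroxy-3-(4-hydroxyphenyl)-5-methoxy-4,7-diphenyl-1-benzofuran-2(3H)-one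
Product: 23 3-(4-hydroxyphenyl)-5-methoxy-4,7-diphenyl-1-benzofuran-2,6-dione (CNP0282683.0)
Conditions: DDQ (1.05 equiv), 1,4-dioxane, rt
Reagents that add atoms: none
Why: DDQ dehydrogenation of a para-hydroxybenzylic C–H compound to a para-quinone methide, in which hydride abstraction from the doubly benzylic C3–H and loss of the O6 proton give the C3=C3a and C6=O quinoid ring A, removing the only stereocentre and leaving a chromophore conjugated to the lactone carbonyl and the 4-hydroxyphenyl group.

**Compound list**

1 | isovanillin (3-hydroxy-4-methoxybenzaldehyde) | COc1ccc(C=O)cc1O | starting material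
2 | benzyl bromide | BrCc1ccccc1 | starting material
3 | 3-(benzyloxy)-4-methoxybenzaldehyde | COc1ccc(C=O)cc1OCc1ccccc1 | intermediate
4 | meta-chloroperbenzoic acid | OOC(=O)c1cccc(Cl)c1 | starting material
5 | 3-(benzyloxy)-4-methoxyphenyl formate | COc1ccc(OC=O)cc1OCc1ccccc1 | intermediate
6 | 3-(benzyloxy)-4-methoxyphenol | COc1ccc(O)cc1OCc1ccccc1 | intermediate
7 | 4-hydroxymandelic acid (racemic) | OC(C(=O)O)c1ccc(O)cc1 | starting material
8 | 2-[4-(benzyloxy)-2-hydroxy-5-methoxyphenyl]-2-(4-hydroxyphenyl)acetic acid (racemic) | COc1cc(C(C(=O)O)c2ccc(O)cc2)c(O)cc1OCc1ccccc1 | intermediate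
9 | 6-(benzyloxy)-3-(4-hydroxyphenyl)-5-methoxy-1-benzofuran-2(3H)-one (racemic) | COc1cc2c(cc1OCc1ccccc1)OC(=O)C2c1ccc(O)cc1 | intermediate
10 | pivaloyl chloride | CC(C)(C)C(=O)Cl | starting material
11 | 4-[6-(benzyloxy)-5-methoxy-2-oxo-2,3-dihydro-1-benzofuran-3-yl]phenyl pivalate (racemic) | COc1cc2c(cc1OCc1ccccc1)OC(=O)C2c1ccc(OC(=O)C(C)(C)C)cc1 | intermediate
12 | N-bromosuccinimide | O=C1CCC(=O)N1Br | starting material
13 | 4-[6-(benzyloxy)-7-bromo-5-methoxy-2-oxo-2,3-dihydro-1-benzofuran-3-yl]phenyl pivalate (racemic) | COc1cc2c(c(Br)c1OCc1ccccc1)OC(=O)C2c1ccc(OC(=O)C(C)(C)C)cc1 | intermediate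
14 | 4-[6-(benzyloxy)-4-bromo-5-methoxy-2-oxo-2,3-dihydro-1-benzofuran-3-yl]phenyl pivalate (racemic) | COc1c(Br)c2c(cc1OCc1ccccc1)OC(=O)C2c1ccc(OC(=O)C(C)(C)C)cc1 | intermediate
15 | 4-[6-(benzyloxy)-4,7-dibromo-5-methoxy-2-oxo-2,3-dihydro-1-benzofuran-3-yl]phenyl pivalate (racemic) | COc1c(Br)c2c(c(Br)c1OCc1ccccc1)OC(=O)C2c1ccc(OC(=O)C(C)(C)C)cc1 | intermediate
16 | phenylboronic acid | OB(O)c1ccccc1 | starting material
17 | 4-[6-(benzyloxy)-4-bromo-5-methoxy-2-oxo-7-phenyl-2,3-dihydro-1-benzofuran-3-yl]phenyl pivalate (racemic) | COc1c(Br)c2c(c(-c3ccccc3)c1OCc1ccccc1)OC(=O)C2c1ccc(OC(=O)C(C)(C)C)cc1 | intermediate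
18 | 4-[6-(benzyloxy)-7-bromo-5-methoxy-2-oxo-4-phenyl-2,3-dihydro-1-benzofuran-3-yl]phenyl pivalate (racemic) | COc1c(-c3ccccc3)c2c(c(Br)c1OCc1ccccc1)OC(=O)C2c1ccc(OC(=O)C(C)(C)C)cc1 | intermediate
19 | 4-[6-(benzyloxy)-5-methoxy-2-oxo-4,7-diphenyl-2,3-dihydro-1-benzofuran-3-yl]phenyl pivalate (racemic) | COc1c(-c3ccccc3)c2c(c(-c3ccccc3)c1OCc1ccccc1)OC(=O)C2c1ccc(OC(=O)C(C)(C)C)cc1 | intermediate
20 | 2-[4-(benzyloxy)-2-hydroxy-5-methoxy-3,6-diphenylphenyl]-2-(4-hydroxyphenyl)acetic acid (racemic) | OC(=O)C(c1ccc(O)cc1)c1c(O)c(-c2ccccc2)c(OCc2ccccc2)c(OC)c1-c1ccccc1 | intermediate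
21 | 6-(benzyloxy)-3-(4-hydroxyphenyl)-5-methoxy-4,7-diphenyl-1-benzofuran-2(3H)-one (racemic) | COc1c(-c3ccccc3)c2c(c(-c3ccccc3)c1OCc1ccccc1)OC(=O)C2c1ccc(O)cc1 | intermediate
22 | 6-hydroxy-3-(4-hydroxyphenyl)-5-methoxy-4,7-diphenyl-1-benzofuran-2(3H)-one (racemic) | COc1c(-c3ccccc3)c2c(c(-c3ccccc3)c1O)OC(=O)C2c1ccc(O)cc1 | intermediate
23 | 3-(4-hydroxyphenyl)-5-methoxy-4,7-diphenyl-1-benzofuran-2,6-dione (CNP0282683.0) | COC1=C(c2ccccc2)C2=C(c3ccc(O)cc3)C(=O)OC2=C(c2ccccc2)C1=O | target

**Count and risks**

Total step count: 9. Longest linear sequence: 9 steps (isovanillin 1 to target 23).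

Steps most likely to fail, in order of risk:

Step 6 (twofold Suzuki–Miyaura coupling). K3PO4 converts the lactone into its enolate, and this may divert the catalyst into arylation or oxidative coupling at C3. Oxidative addition into the now very electron-rich ring may also stall after the first coupling, leaving monobromide or protodebrominated material. The fallback sets out from 15 and comes back at 19. It replaces the base-dependent boron transmetalation by a base-free zinc one: a Negishi coupling with commercial phenylzinc bromide (4 equiv, added slowly) under Pd(OAc)2 and SPhos in THF at 50 °C. No stoichiometric base is present, so the lactone stays protonated, and any zinc enolate formed by adventitious deprotonation is returned to the lactone on aqueous NH4Cl work-up. This fallback makes no compound outside the list (F0).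

Step 5 (dibromination). The second nuclear bromination must occur at a position that is only ortho-activated. It may therefore become slow enough that substitution at the enolisable, doubly benzylic C3–H competes, giving mixtures brominated at C3. The fallback sets out from 11 and comes back at 15. The bromination is pushed past the mixture with NBS (3.3 equiv) in MeCN to 4-[6-(benzyloxy)-3,4,7-tribromo-5-methoxy-2-oxo-2,3-dihydro-1-benzofuran-3-yl]phenyl pivalate F1. The tertiary α-bromo lactone position is then reduced selectively with zinc dust in AcOH/THF at rt. This is a Reformatsky-type reduction through the zinc enolate, which should leave the two aryl bromides untouched, and protonation gives 15.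

Step 3 (acid condensation). Under TsOH at 90 °C the O6 benzyl group may be lost or transferred to the electron-rich rings, and self-condensation of 4-hydroxymandelic acid may compete with the cross reaction. The fallback sets out from 6 and comes back at 9. It reverses the roles of the two rings. Phenol 6 is hydroxyalkylated with glyoxylic acid in aqueous NaOH at rt. Attack occurs ortho to the phenoxide at the carbon para to the benzyloxy group, since the para position is blocked by the methoxy group. This gives 2-[4-(benzyloxy)-2-hydroxy-5-methoxyphenyl]-2-hydroxyacetic acid F2. F2 is then treated with excess phenol and catalytic TsOH in AcOH at 40–50 °C. The benzylic cation now sits on the trioxygenated ring and should ionise under much milder acid than the original condensation. Phenol attacks mainly through its para position and the hydroxy acid lactonises to 9; a minor ortho-linked isomer would be removed by chromatography. This is the known glyoxylic acid/phenol/arene route to 3-arylbenzofuranones.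

**Further compounds**

F0 | step 6 | none | none
F1 | step 5 | 4-[6-(benzyloxy)-3,4,7-tribromo-5-methoxy-2-oxo-2,3-dihydro-1-benzofuran-3-yl]phenyl pivalate (racemic) | COc1c(Br)c2c(c(Br)c1OCc1ccccc1)OC(=O)C2(Br)c1ccc(OC(=O)C(C)(C)C)cc1
F2 | step 3 | 2-[4-(benzyloxy)-2-hydroxy-5-methoxyphenyl]-2-hydroxyacetic acid (racemic) | COc1cc(C(O)C(=O)O)c(O)cc1OCc1ccccc1
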